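**Plan**

- Locants follow gibberellane numbering (ring A C1–C5, C10; ring B C5, C6, C8–C10; ring C C8, C9, C11–C14; ring D C8, C13–C16; C7 on C6, C18 and C19 on C4, C20 on C10, C17 on C16).
- Retrosynthesis: once the benzyl-type protecting groups, the C3 carbinol and the C11–C12 saturation are taken back, C4–C5 and C9–C10 are cut in one operation. This is possible because C4 lies between the C3 oxygen and the C19 carboxyl (a β-keto ester) and is followed by C5, the methyl-bearing C10 and C9, so a C4 radical can close ring A and the C10 radical it leaves can close ring B onto a C9=C11 alkene.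
- The open-chain β-keto ester is cut at C1–C2 (acetoacetate dianion plus allylic bromide), C5=C10 (Wittig), C6–C7 (α-hydroxymethylation), C13–C16 (aldol) and C6–C8 (Claisen), back to 3-ethoxycyclohex-2-en-1-one.
- Forward order: ring C is the starting ring; C8 becomes quaternary by an Eschenmoser–Claisen shift; ring D closes by an intramolecular aldol addition; the C12 oxygen is removed while C9=C11 is parked as a sulfide; the chain C6→C19 is attached; rings A and B close together last.
- Stereochemistry: an oxazaborolidine reduction fixes a carbinol whose chirality is passed to C8; the bridge and a chelated aldol fix C13 and C16; an enamine catalyst fixes C6; C6, C8 and the E alkene direct C4, C5, C10 and C9 in the radical step; a bulky hydride sets C3.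

Key step: step 19

Remark: 26 is carried as both C4 epimers because they give the same C4 radical; "endo" at C16 means the face turned towards C11/C12, and α/β refer to the usual gibberellin drawing with the C20 methyl α.

**Route**

Step 1
Reactants: 1 3-ethoxycyclohex-2-en-1-one
Product: 3 3-allylcyclohex-2-en-1-one, via 1-allyl-3-ethoxycyclohex-2-en-1-ol 2 (not isolated)
Conditions: allylMgBr (1.2 equiv), THF, 0 °C; then 1 M aq. HCl, 0 °C, short contact
Reagents that add atoms: allylmagnesium bromide, C=CC[Mg]Br; water, O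
Why: Stork–Danheiser alkylative carbonyl transposition: the Grignard reagent adds 1,2 to the vinylogous ester, and cold dilute acid hydrolyses the enol ether and expels the tertiary hydroxyl, leaving the allyl group on the β-carbon of the new enone without moving the skipped diene into conjugation.

Step 2
Reactants: 3 3-allylcyclohex-2-en-1-one
Product: 4 (1R)-3-allylcyclohex-2-en-1-ol
Conditions: (S)-2-methyl-CBS-oxazaborolidine (0.1 equiv), catecholborane (1.5 equiv), toluene, −78 °C; MeOH, aq. NaHCO3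
Reagents that add atoms: none
Why: Corey–Bakshi–Shibata reduction: the alkenyl branch of the enone behaves as the large group on the oxazaborolidine–borane complex, so hydride reaches one carbonyl face and the future C11 carbinol is set as R, while catecholborane at −78 °C leaves the terminal alkene alone.

Step 3
Reactants: 4 (1R)-3-allylcyclohex-2-en-1-ol
Product: 6 2-[(1S)-1-allylcyclohex-2-en-1-yl]-N,N-dimethylacetamide, via ketene N,O-acetal 5 (not isolated)
Conditions: MeC(OMe)2NMe2 (4 equiv), xylene, 140 °C, sealed tube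
Reagents that add atoms: N,N-dimethylacetamide dimethyl acetal, CC(OC)(OC)N(C)C
Why: Eschenmoser–Claisen rearrangement: loss of methanol gives the ketene N,O-acetal, whose [3,3] shift is suprafacial across the ring, so the C11–O stereocentre is traded for the quaternary C8 (S), C6 arrives as CH2 and the alkene ends at C9=C11.

Step 4
Reactants: 6 2-[(1S)-1-allylcyclohex-2-en-1-yl]-N,N-dimethylacetamide
Product: 7 N,N-dimethyl-2-[(1S)-1-(2-oxopropyl)cyclohex-2-en-1-yl]acetamide
Conditions: PdCl2 (10 mol %), CuCl (1 equiv), O2 (1 atm), DMF–H2O 7:1, rt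
Reagents that add atoms: water, O
Why: Tsuji–Wacker oxidation: divalent palladium hydroxypalladates the terminal monosubstituted alkene at its internal carbon far faster than the cis-disubstituted ring alkene, giving the methyl ketone that supplies C16 and C17.

Step 5
Reactants: 7 N,N-dimethyl-2-[(1S)-1-(2-oxopropyl)cyclohex-2-en-1-yl]acetamide
Product: 8 N,N-dimethyl-2-[(1S)-4-oxo-1-(2-oxopropyl)cyclohex-2-en-1-yl]acetamide
Conditions: Rh2(cap)4 (dirhodium tetrakis(caprolactamate), 1 mol %), t-BuOOH (5 equiv), K2CO3 (0.5 equiv), CH2Cl2, rt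
Reagents that add atoms: tert-butyl hydroperoxide, CC(C)(C)OO
Why: Allylic C–H oxidation by tert-butylperoxyl radicals: C12 is the only allylic methylene of the ring alkene because C8 is quaternary, so hydrogen abstraction, peroxide capture and loss of tert-butanol give the 4,4-disubstituted cyclohex-2-enone.

Step 6
Reactants: 8 N,N-dimethyl-2-[(1S)-4-oxo-1-(2-oxopropyl)cyclohex-2-en-1-yl]acetamide
Product: 9 2-[(1S,5R,6S)-6-hydroxy-6-methyl-4-oxobicyclo[3.2.1]oct-2-en-1-yl]-N,N-dimethylacetamide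
Conditions: LiN(SiMe3)2 (1.0 equiv), THF, −78 → −20 °C; AcOH, −78 °C
Reagents that add atoms: none
Why: Intramolecular aldol addition to a bridged ketol: C13 is the only enolisable ring position of the enone and its enolate closes ring D onto the C16 ketone (5-enolexo-exo-trig); C13 is fixed by the bridge to C8, and the lithium chelate between the C12 and C16 oxygens puts the new hydroxyl endo and the methyl exo.

Step 7
Reactants: 9 2-[(1S,5R,6S)-6-hydroxy-6-methyl-4-oxobicyclo[3.2.1]oct-2-en-1-yl]-N,N-dimethylacetamide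
Product: 10 2-[(1S,2R,5R,6S)-6-hydroxy-6-methyl-4-oxo-2-(phenylsulfanyl)bicyclo[3.2.1]octan-1-yl]-N,N-dimethylacetamide
Conditions: PhSH (1.5 equiv), Et3N (0.2 equiv), CH2Cl2, 0 °C → rt
Reagents that add atoms: thiophenol, Sc1ccccc1
Why: Thia-Michael addition: the thiolate adds to C9 from the face away from the C15–C16 bridge and stores the future C9=C11 alkene as a sulfide, so the C12 carbonyl can be removed without an allylic intermediate; the C9 configuration is of no consequence.

Step 8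
Reactants: 10 2-[(1S,2R,5R,6S)-6-hydroxy-6-methyl-4-oxo-2-(phenylsulfanyl)bicyclo[3.2.1]octan-1-yl]-N,N-dimethylacetamide
Product: 11 2-[(1S,2R,5S,6S)-6-hydroxy-6-methyl-2-(phenylsulfanyl)-4-(2-tosylhydrazinylidene)bicyclo[3.2.1]octan-1-yl]-N,N-dimethylacetamide
Conditions: TsNHNH2 (1.3 equiv), AcOH (cat.), MeOH, rt → 40 °C
Reagents that add atoms: 4-methylbenzenesulfonohydrazide, Cc1ccc(S(=O)(=O)NN)cc1
Why: Condensation of the C12 ketone with tosylhydrazide, an ordinary hydrazone formation that leaves the amide, the tertiary alcohol and the sulfide untouched.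

Step 9
Reactants: 11 2-[(1S,2R,5S,6S)-6-hydroxy-6-methyl-2-(phenylsulfanyl)-4-(2-tosylhydrazinylidene)bicyclo[3.2.1]octan-1-yl]-N,N-dimethylacetamide
Product: 13 2-[(1S,2R,5R,6S)-6-hydroxy-6-methyl-2-(phenylsulfanyl)bicyclo[3.2.1]octan-1-yl]-N,N-dimethylacetamide, via tosylhydrazine 12 (not isolated)
Conditions: catecholborane (3 equiv), CHCl3, 0 °C; then NaOAc·3H2O, 60 °C
Reagents that add atoms: none
Why: Catecholborane reduction of a tosylhydrazone (Caglioti-type deoxygenation): hydride adds to C=N, acetate expels sulfinate and the diazene loses N2, leaving C12 as CH2 under conditions mild enough for the tertiary alcohol.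

Step 10
Reactants: 13 2-[(1S,2R,5R,6S)-6-hydroxy-6-methyl-2-(phenylsulfanyl)bicyclo[3.2.1]octan-1-yl]-N,N-dimethylacetamide
Product: 15 2-[(1S,5R,6S)-6-hydroxy-6-methylbicyclo[3.2.1]oct-2-en-1-yl]-N,N-dimethylacetamide, via sulfoxide 14 (not isolated)
Conditions: mCPBA (1.05 equiv), CH2Cl2, −78 °C; aq. NaHCO3 wash; then toluene, 110 °C
Reagents that add atoms: none
Why: Sulfide oxidation and thermal syn-elimination of the sulfoxide: C8 carries no hydrogen, so the only β-hydrogens are on C11 and the alkene can form only as C9=C11.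

Step 11
Reactants: 15 2-[(1S,5R,6S)-6-hydroxy-6-methylbicyclo[3.2.1]oct-2-en-1-yl]-N,N-dimethylacetamide
Product: 16 2-[(1S,5R,6S)-6-hydroxy-6-methylbicyclo[3.2.1]oct-2-en-1-yl]acetaldehyde
Conditions: Cp2Zr(H)Cl (2.5 equiv), THF, rt, 30 min; silica gel
Reagents that add atoms: none
Why: Reduction of a tertiary amide with Cp2Zr(H)Cl: hydrozirconation of the amide carbonyl gives a zirconated N,O-hemiaminal that survives until work-up, so reduction stops at the aldehyde and is faster than hydrozirconation of the hindered ring alkene.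

Step 12
Reactants: 16 2-[(1S,5R,6S)-6-hydroxy-6-methylbicyclo[3.2.1]oct-2-en-1-yl]acetaldehyde
Product: 17 (2S)-3-hydroxy-2-[(1R,5R,6S)-6-hydroxy-6-methylbicyclo[3.2.1]oct-2-en-1-yl]propanal
Conditions: aq. CH2O (37 %, 3 equiv), (R)-α,α-diphenylprolinol trimethylsilyl ether (20 mol %), pH 7 phosphate buffer, toluene, rt
Reagents that add atoms: formaldehyde, C=O
Why: Enamine-catalysed α-hydroxymethylation of an aldehyde: the E-enamine is shielded on one face by the CPh2OSiMe3 group and formaldehyde enters from the other, so the (R)-catalyst, not the bicycle, should set C6 as S.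

Step 13
Reactants: 17 (2S)-3-hydroxy-2-[(1R,5R,6S)-6-hydroxy-6-methylbicyclo[3.2.1]oct-2-en-1-yl]propanal
Product: 18 (2S)-3-[(benzyloxy)methoxy]-2-[(1R,5R,6S)-6-hydroxy-6-methylbicyclo[3.2.1]oct-2-en-1-yl]propanal
Conditions: BnOCH2Cl (1.5 equiv), i-Pr2NEt (2.5 equiv), CH2Cl2, 0 °C, crude 17 used at once
Reagents that add atoms: benzyl chloromethyl ether, ClCOCc1ccccc1
Why: O-alkylation of the primary alcohol with a reactive α-chloro ether under a hindered amine base; the tertiary C16 alcohol is too hindered to react at 0 °C, and the benzyloxymethyl group falls off in the final hydrogenolysis.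

Step 14
Reactants: 18 (2S)-3-[(benzyloxy)methoxy]-2-[(1R,5R,6S)-6-hydroxy-6-methylbicyclo[3.2.1]oct-2-en-1-yl]propanal; 19 ethyl 2-(triphenylphosphoranylidene)propanoate
Product: 20 ethyl (2E,4S)-5-[(benzyloxy)methoxy]-4-[(1R,5R,6S)-6-hydroxy-6-methylbicyclo[3.2.1]oct-2-en-1-yl]-2-methylpent-2-enoate
Conditions: 19 (2 equiv), toluene, 90 °C
Reagents that add atoms: none
Why: Wittig olefination with a stabilised α-methyl ylide: reversible oxaphosphetane formation funnels to the E-trisubstituted enoate (C5=C10), and the salt-free neutral conditions spare the C6 stereocentre.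

Step 15
Reactants: 20 ethyl (2E,4S)-5-[(benzyloxy)methoxy]-4-[(1R,5R,6S)-6-hydroxy-6-methylbicyclo[3.2.1]oct-2-en-1-yl]-2-methylpent-2-enoate
Product: 21 (2E,4S)-5-[(benzyloxy)methoxy]-4-[(1R,5R,6S)-6-hydroxy-6-methylbicyclo[3.2.1]oct-2-en-1-yl]-2-methylpent-2-en-1-ol
Conditions: i-Bu2AlH (3.5 equiv), CH2Cl2, −78 °C; Rochelle salt
Reagents that add atoms: none
Why: 1,2-reduction of the conjugated ester to the allylic alcohol (C1) by an electrophilic aluminium hydride, which touches neither the acetal nor the alkenes.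

Step 16
Reactants: 21 (2E,4S)-5-[(benzyloxy)methoxy]-4-[(1R,5R,6S)-6-hydroxy-6-methylbicyclo[3.2.1]oct-2-en-1-yl]-2-methylpent-2-en-1-ol
Product: 22 (1R,5R,6S)-1-{(2S,3E)-1-[(benzyloxy)methoxy]-5-bromo-4-methylpent-3-en-2-yl}-6-methylbicyclo[3.2.1]oct-2-en-6-ol
Conditions: CBr4 (1.3 equiv), PPh3 (1.3 equiv), CH2Cl2, 0 °C; used crude
Reagents that add atoms: carbon tetrabromide, BrC(Br)(Br)Br
Why: Appel bromination: the primary allylic alkoxyphosphonium ion is displaced by bromide in an SN2 step much faster than anything happens at the tertiary C16 alcohol.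

Step 17
Reactants: 23 benzyl 3-oxobutanoate
Product: 24 benzyl 2-methyl-3-oxobutanoate
Conditions: K2CO3 (1.1 equiv), MeI (1.05 equiv), acetone, 40 °C
Reagents that add atoms: iodomethane, CI
Why: C-alkylation of a β-keto ester enolate, which supplies the C18 methyl on the future C4.

Step 18
Reactants: 24 benzyl 2-methyl-3-oxobutanoate; 22 (1R,5R,6S)-1-{(2S,3E)-1-[(benzyloxy)methoxy]-5-bromo-4-methylpent-3-en-2-yl}-6-methylbicyclo[3.2.1]oct-2-en-6-ol
Product: 26 benzyl (6E,8S)-9-[(benzyloxy)methoxy]-8-[(1R,5R,6S)-6-hydroxy-6-methylbicyclo[3.2.1]oct-2-en-1-yl]-2,6-dimethyl-3-oxonon-6-enoate, via dianion 25 (not isolated)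
Conditions: 24 (3 equiv), NaH (3 equiv), THF, 0 °C; n-BuLi (3 equiv), 0 °C; then 22 (1 equiv), 0 °C; aq. NH4Cl
Reagents that add atoms: none
Why: Dianion alkylation of an acetoacetate: the more basic terminal carbanion (future C2) displaces the allylic bromide at C1, one equivalent of dianion being spent on the C16 hydroxyl, and C4 is left as an epimer mixture that converges in the next step.

Step 19
Reactants: 26 benzyl (6E,8S)-9-[(benzyloxy)methoxy]-8-[(1R,5R,6S)-6-hydroxy-6-methylbicyclo[3.2.1]oct-2-en-1-yl]-2,6-dimethyl-3-oxonon-6-enoate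
Product: 27 benzyl 7-[(benzyloxy)methoxy]-16-hydroxy-3-oxo-ent-gibberell-11-en-19-oate (16-OH endo)
Conditions: Mn(OAc)3·2H2O (2.2 equiv), Cu(OAc)2·H2O (1.0 equiv), degassed AcOH (0.05 M), 25 → 40 °C
Reagents that add atoms: none
Why: Oxidative free-radical bicyclisation of an unsaturated α-methyl β-keto ester, the manganese triacetate/copper diacetate polycyclisation known for 6-endo/5-exo tandem closures: trivalent manganese forms the enolate of either C4 epimer and oxidises it to the electrophilic C4 radical, which adds to C5 of the E-trisubstituted alkene through a chair transition state (ring A, 6-endo, tertiary radical at C10); the C10 radical then adds to C9 of the bicyclooctene (ring B, 5-exo) and divalent copper converts the secondary C11 radical into the less substituted C11=C12 alkene. C4 follows the established preference of this reaction type for an in-plane ketone and an axial ester, cis to the C20 methyl. C5 is controlled by C6: with H6 eclipsing the alkene to avoid allylic 1,3-strain with C20, the radical enters on the face of the CH2OBOM group, anti to the quaternary C8. C10 is set in the second closure, in which the chair radical bonds through its equatorial lobe (axial C20, trans A/B), as tertiary cyclohexyl radicals do when they form hydrindanes with an angular methyl. C9 is set by the bicycle: the C5–C6–C8 tether delivers C10 to the alkene face turned away from the C15–C16 bridge and its endo hydroxyl (cis B/C). The step needs 6-endo before 5-exo closure, secured by the C10 methyl that makes the endo radical tertiary, and a second closure that outruns oxidation of the C10 radical, secured by the nearness of C9 and by holding Cu(OAc)2 to one equivalent at high dilution.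

Step 20
Reactants: 27 benzyl 7-[(benzyloxy)methoxy]-16-hydroxy-3-oxo-ent-gibberell-11-en-19-oate
Product: 28 benzyl 7-[(benzyloxy)methoxy]-3,16-dihydroxy-ent-gibberell-11-en-19-oate (3-OH axial, cis to C18)
Conditions: LiBH(s-Bu)3 (3 equiv), THF, −78 °C; aq. NH4Cl at −78 °C
Reagents that add atoms: none
Why: Ketone reduction by a bulky trialkylborohydride, which attacks the C3 carbonyl along the equatorial trajectory and gives the axial alcohol, as with 4,4-disubstituted 3-oxo terpenoids; the hindered ester and the alkene are inert at −78 °C.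

Step 21
Reactants: 28 benzyl 7-[(benzyloxy)methoxy]-3,16-dihydroxy-ent-gibberell-11-en-19-oate
Product: 29 CNP0170663.1 (3,7,16-trihydroxy-ent-gibberellan-19-oic acid; 3-OH axial, 16-OH endo)
Conditions: H2 (1 atm), Pd/C (10 %), EtOAc–MeOH, rt
Reagents that add atoms: none
Why: Hydrogenation over palladium on carbon saturates the cis-disubstituted C11=C12 alkene and cleaves both benzylic C–O bonds, freeing the C19 acid and, after loss of formaldehyde from the hemiformal, the C7 alcohol; no stereocentre is formed or disturbed.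

**Compound list**

1 | 3-ethoxycyclohex-2-en-1-one | CCOC1=CC(=O)CCC1 | starting material
2 | 1-allyl-3-ethoxycyclohex-2-en-1-ol (racemic, formed as its magnesium alkoxide) | C=CCC1(O)C=C(OCC)CCC1 | intermediate
3 | 3-allylcyclohex-2-en-1-one | C=CCC1=CC(=O)CCC1 | intermediate
4 | (1R)-3-allylcyclohex-2-en-1-ol | C=CCC1=C[C@H](O)CCC1 | intermediate
5 | 1-{[(1R)-3-allylcyclohex-2-en-1-yl]oxy}-N,N-dimethylethen-1-amine (ketene N,O-acetal) | C=CCC1=C[C@H](OC(=C)N(C)C)CCC1 | intermediate
6 | 2-[(1S)-1-allylcyclohex-2-en-1-yl]-N,N-dimethylacetamide | CN(C)C(=O)C[C@]1(CC=C)C=CCCC1 | intermediate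
7 | N,N-dimethyl-2-[(1S)-1-(2-oxopropyl)cyclohex-2-en-1-yl]acetamide | CN(C)C(=O)C[C@]1(CC(C)=O)C=CCCC1 | intermediate
8 | N,N-dimethyl-2-[(1S)-4-oxo-1-(2-oxopropyl)cyclohex-2-en-1-yl]acetamide | CN(C)C(=O)C[C@]1(CC(C)=O)C=CC(=O)CC1 | intermediate
9 | 2-[(1S,5R,6S)-6-hydroxy-6-methyl-4-oxobicyclo[3.2.1]oct-2-en-1-yl]-N,N-dimethylacetamide (OH endo) | CN(C)C(=O)C[C@@]12C[C@@H](C(=O)C=C1)[C@@](C)(O)C2 | intermediate
10 | 2-[(1S,2R,5R,6S)-6-hydroxy-6-methyl-4-oxo-2-(phenylsulfanyl)bicyclo[3.2.1]octan-1-yl]-N,N-dimethylacetamide | CN(C)C(=O)C[C@@]12C[C@@H](C(=O)C[C@H]1Sc3ccccc3)[C@@](C)(O)C2 | intermediate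
11 | 2-[(1S,2R,5S,6S)-6-hydroxy-6-methyl-2-(phenylsulfanyl)-4-(2-tosylhydrazinylidene)bicyclo[3.2.1]octan-1-yl]-N,N-dimethylacetamide | CN(C)C(=O)C[C@@]12C[C@@H](C(=NNS(=O)(=O)c3ccc(C)cc3)C[C@H]1Sc4ccccc4)[C@@](C)(O)C2 | intermediate
12 | 2-[(1S,2R,5S,6S)-6-hydroxy-6-methyl-2-(phenylsulfanyl)-4-(2-tosylhydrazinyl)bicyclo[3.2.1]octan-1-yl]-N,N-dimethylacetamide (C4 epimers) | CN(C)C(=O)C[C@@]12C[C@@H](C(NNS(=O)(=O)c3ccc(C)cc3)C[C@H]1Sc4ccccc4)[C@@](C)(O)C2 | intermediate
13 | 2-[(1S,2R,5R,6S)-6-hydroxy-6-methyl-2-(phenylsulfanyl)bicyclo[3.2.1]octan-1-yl]-N,N-dimethylacetamide | CN(C)C(=O)C[C@@]12C[C@@H](CC[C@H]1Sc3ccccc3)[C@@](C)(O)C2 | intermediate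
14 | 2-[(1S,2R,5R,6S)-6-hydroxy-6-methyl-2-(phenylsulfinyl)bicyclo[3.2.1]octan-1-yl]-N,N-dimethylacetamide (sulfur epimers) | CN(C)C(=O)C[C@@]12C[C@@H](CC[C@H]1S(=O)c3ccccc3)[C@@](C)(O)C2 | intermediate
15 | 2-[(1S,5R,6S)-6-hydroxy-6-methylbicyclo[3.2.1]oct-2-en-1-yl]-N,N-dimethylacetamide | CN(C)C(=O)C[C@@]12C[C@@H](CC=C1)[C@@](C)(O)C2 | intermediate
16 | 2-[(1S,5R,6S)-6-hydroxy-6-methylbicyclo[3.2.1]oct-2-en-1-yl]acetaldehyde | O=CC[C@@]12C[C@@H](CC=C1)[C@@](C)(O)C2 | intermediate
17 | (2S)-3-hydroxy-2-[(1R,5R,6S)-6-hydroxy-6-methylbicyclo[3.2.1]oct-2-en-1-yl]propanal | O=C[C@H](CO)[C@@]12C[C@@H](CC=C1)[C@@](C)(O)C2 | intermediate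
18 | (2S)-3-[(benzyloxy)methoxy]-2-[(1R,5R,6S)-6-hydroxy-6-methylbicyclo[3.2.1]oct-2-en-1-yl]propanal | O=C[C@H](COCOCc3ccccc3)[C@@]12C[C@@H](CC=C1)[C@@](C)(O)C2 | intermediate
19 | ethyl 2-(triphenylphosphoranylidene)propanoate | CCOC(=O)C(C)=P(c1ccccc1)(c1ccccc1)c1ccccc1 | starting material
20 | ethyl (2E,4S)-5-[(benzyloxy)methoxy]-4-[(1R,5R,6S)-6-hydroxy-6-methylbicyclo[3.2.1]oct-2-en-1-yl]-2-methylpent-2-enoate | CCOC(=O)/C(C)=C/[C@H](COCOCc3ccccc3)[C@@]12C[C@@H](CC=C1)[C@@](C)(O)C2 | intermediate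
21 | (2E,4S)-5-[(benzyloxy)methoxy]-4-[(1R,5R,6S)-6-hydroxy-6-methylbicyclo[3.2.1]oct-2-en-1-yl]-2-methylpent-2-en-1-ol | OC/C(C)=C/[C@H](COCOCc3ccccc3)[C@@]12C[C@@H](CC=C1)[C@@](C)(O)C2 | intermediate
22 | (1R,5R,6S)-1-{(2S,3E)-1-[(benzyloxy)methoxy]-5-bromo-4-methylpent-3-en-2-yl}-6-methylbicyclo[3.2.1]oct-2-en-6-ol | BrC/C(C)=C/[C@H](COCOCc3ccccc3)[C@@]12C[C@@H](CC=C1)[C@@](C)(O)C2 | intermediate
23 | benzyl 3-oxobutanoate (benzyl acetoacetate) | CC(=O)CC(=O)OCc1ccccc1 | starting material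
24 | benzyl 2-methyl-3-oxobutanoate (racemic) | CC(=O)C(C)C(=O)OCc1ccccc1 | intermediate
25 | sodium lithium dianion of benzyl 2-methyl-3-oxobutanoate | [Na+].[Li+].[CH2-]C(=O)[C-](C)C(=O)OCc1ccccc1 | intermediate
26 | benzyl (6E,8S)-9-[(benzyloxy)methoxy]-8-[(1R,5R,6S)-6-hydroxy-6-methylbicyclo[3.2.1]oct-2-en-1-yl]-2,6-dimethyl-3-oxonon-6-enoate (C2 epimers; C2 is C4 of the target) | O=C(OCc1ccccc1)C(C)C(=O)CC/C(C)=C/[C@H](COCOCc3ccccc3)[C@@]12C[C@@H](CC=C1)[C@@](C)(O)C2 | intermediate
27 | benzyl 7-[(benzyloxy)methoxy]-16-hydroxy-3-oxo-ent-gibberell-11-en-19-oate (5β-H, 6β-CH2O, 9β-H, 10α-CH3, 4α-CO2Bn, 16-OH endo) | C[C@@]12CCC(=O)[C@@](C)(C(=O)OCc3ccccc3)[C@H]1[C@H](COCOCc4ccccc4)[C@@]13C[C@@H](C=C[C@@H]21)[C@@](C)(O)C3 | intermediate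
28 | benzyl 7-[(benzyloxy)methoxy]-3,16-dihydroxy-ent-gibberell-11-en-19-oate (3-OH axial, cis to C18) | C[C@@]12CC[C@H](O)[C@@](C)(C(=O)OCc3ccccc3)[C@H]1[C@H](COCOCc4ccccc4)[C@@]13C[C@@H](C=C[C@@H]21)[C@@](C)(O)C3 | intermediate
29 | CNP0170663.1, 3,7,16-trihydroxy-ent-gibberellan-19-oic acid (3-OH axial, 16-OH endo) | C[C@@]12CC[C@H](O)[C@@](C)(C(=O)O)[C@H]1[C@H](CO)[C@@]13C[C@@H](CC[C@@H]21)[C@@](C)(O)C3 | target

**Step count and risks**

Total step count: 21. Longest linear sequence: 20 steps (steps 1–16 and 18–21; step 17 is a one-step side branch).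

Steps most likely to fail:

1. Step 19. The tertiary C10 radical may be oxidised before it reaches the hindered C9, so that ring B does not close, and the facial preference at C5 may be eroded. Fallback, from 26 back to 29: the same two bonds are made in a reductive chain with no oxidant present. Deprotonation of 26 (NaH, THF, −78 °C) and bromination with N-bromosuccinimide should give benzyl (6E,8S)-9-[(benzyloxy)methoxy]-2-bromo-8-[(1R,5R,6S)-6-hydroxy-6-methylbicyclo[3.2.1]oct-2-en-1-yl]-2,6-dimethyl-3-oxonon-6-enoate F1. Slow addition of Bu3SnH and azobisisobutyronitrile in benzene at 80 °C generates the C4 radical by bromine abstraction; both rings close as before and hydrogen transfer to C11 gives benzyl 7-[(benzyloxy)methoxy]-16-hydroxy-3-oxo-ent-gibberellan-19-oate F2. LiBH(s-Bu)3 at −78 °C gives benzyl 7-[(benzyloxy)methoxy]-3,16-dihydroxy-ent-gibberellan-19-oate F3, and hydrogenolysis over Pd/C returns to 29.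

2. Step 12. Enamine formation at an aldehyde next to a quaternary carbon may be too slow, the β-hydroxy aldehyde may lose water, and the bicycle may override the catalyst. Fallback, from 16 back to 18: C6 is set by an auxiliary instead. Oxidation of 16 (NaClO2, NaH2PO4, 2-methyl-2-butene) gives 2-[(1S,5R,6S)-6-hydroxy-6-methylbicyclo[3.2.1]oct-2-en-1-yl]acetic acid F4. Pivaloyl chloride and Et3N give the pivalic mixed anhydride F5, which acylates lithiated (R)-4-benzyloxazolidin-2-one to give (4R)-4-benzyl-3-{2-[(1S,5R,6S)-6-hydroxy-6-methylbicyclo[3.2.1]oct-2-en-1-yl]acetyl}oxazolidin-2-one F6. Enolisation with TiCl4 and i-Pr2NEt and reaction with s-trioxane/TiCl4 on the face opposite the benzyl group gives (4R)-4-benzyl-3-{(2S)-3-hydroxy-2-[(1R,5R,6S)-6-hydroxy-6-methylbicyclo[3.2.1]oct-2-en-1-yl]propanoyl}oxazolidin-2-one F7. BnOCH2Cl and i-Pr2NEt give its benzyloxymethyl ether F8, LiBH4 in THF–MeOH gives (2R)-3-[(benzyloxy)methoxy]-2-[(1R,5R,6S)-6-hydroxy-6-methylbicyclo[3.2.1]oct-2-en-1-yl]propan-1-ol F9, and Dess–Martin oxidation returns to 18.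

3. Step 14. Olefination at a carbonyl flanked by a tertiary and a quaternary carbon may stall, and long heating invites epimerisation at C6 or β-elimination of the acetal oxygen. Fallback, from 18 back to 26: the alkene is made by a sigmatropic shift instead. Isopropenylmagnesium bromide (THF, −78 °C) adds to 18 to give (3S)-4-[(benzyloxy)methoxy]-3-[(1R,5R,6S)-6-hydroxy-6-methylbicyclo[3.2.1]oct-2-en-1-yl]-2-methylbut-1-en-3-ylcarbinol, that is the allylic alcohol F10, as both carbinol epimers. Johnson–Claisen rearrangement (MeC(OEt)3, cat. EtCO2H, 140 °C) converts both epimers, through a chair with the large group equatorial, into ethyl (4E,6S)-7-[(benzyloxy)methoxy]-6-[(1R,5R,6S)-6-hydroxy-6-methylbicyclo[3.2.1]oct-2-en-1-yl]-4-methylhept-4-enoate F11. Claisen condensation of F11 with the lithium enolate of benzyl propanoate (LiN(i-Pr)2, THF, −78 → −30 °C) returns to 26.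

Further compounds
F1 | step 19 | benzyl (6E,8S)-9-[(benzyloxy)methoxy]-2-bromo-8-[(1R,5R,6S)-6-hydroxy-6-methylbicyclo[3.2.1]oct-2-en-1-yl]-2,6-dimethyl-3-oxonon-6-enoate | O=C(OCc1ccccc1)C(C)(Br)C(=O)CC/C(C)=C/[C@H](COCOCc3ccccc3)[C@@]12C[C@@H](CC=C1)[C@@](C)(O)C2
F2 | step 19 | benzyl 7-[(benzyloxy)methoxy]-16-hydroxy-3-oxo-ent-gibberellan-19-oate | C[C@@]12CCC(=O)[C@@](C)(C(=O)OCc3ccccc3)[C@H]1[C@H](COCOCc4ccccc4)[C@@]13C[C@@H](CC[C@@H]21)[C@@](C)(O)C3
F3 | step 19 | benzyl 7-[(benzyloxy)methoxy]-3,16-dihydroxy-ent-gibberellan-19-oate (3-OH axial) | C[C@@]12CC[C@H](O)[C@@](C)(C(=O)OCc3ccccc3)[C@H]1[C@H](COCOCc4ccccc4)[C@@]13C[C@@H](CC[C@@H]21)[C@@](C)(O)C3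
F4 | step 12 | 2-[(1S,5R,6S)-6-hydroxy-6-methylbicyclo[3.2.1]oct-2-en-1-yl]acetic acid | OC(=O)C[C@@]12C[C@@H](CC=C1)[C@@](C)(O)C2
F5 | step 12 | 2-[(1S,5R,6S)-6-hydroxy-6-methylbicyclo[3.2.1]oct-2-en-1-yl]acetic pivalic anhydride | CC(C)(C)C(=O)OC(=O)C[C@@]12C[C@@H](CC=C1)[C@@](C)(O)C2
F6 | step 12 | (4R)-4-benzyl-3-{2-[(1S,5R,6S)-6-hydroxy-6-methylbicyclo[3.2.1]oct-2-en-1-yl]acetyl}oxazolidin-2-one | O=C(C[C@@]12C[C@@H](CC=C1)[C@@](C)(O)C2)N1[C@H](Cc2ccccc2)COC1=O
F7 | step 12 | (4R)-4-benzyl-3-{(2S)-3-hydroxy-2-[(1R,5R,6S)-6-hydroxy-6-methylbicyclo[3.2.1]oct-2-en-1-yl]propanoyl}oxazolidin-2-one | O=C([C@H](CO)[C@@]12C[C@@H](CC=C1)[C@@](C)(O)C2)N1[C@H](Cc2ccccc2)COC1=O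
F8 | step 12 | (4R)-4-benzyl-3-{(2S)-3-[(benzyloxy)methoxy]-2-[(1R,5R,6S)-6-hydroxy-6-methylbicyclo[3.2.1]oct-2-en-1-yl]propanoyl}oxazolidin-2-one | O=C([C@H](COCOCc3ccccc3)[C@@]12C[C@@H](CC=C1)[C@@](C)(O)C2)N1[C@H](Cc2ccccc2)COC1=O
F9 | step 12 | (2R)-3-[(benzyloxy)methoxy]-2-[(1R,5R,6S)-6-hydroxy-6-methylbicyclo[3.2.1]oct-2-en-1-yl]propan-1-ol | OC[C@H](COCOCc3ccccc3)[C@@]12C[C@@H](CC=C1)[C@@](C)(O)C2
F10 | step 14 | (4S)-5-[(benzyloxy)methoxy]-4-[(1R,5R,6S)-6-hydroxy-6-methylbicyclo[3.2.1]oct-2-en-1-yl]-2-methylpent-1-en-3-ol (C3 epimers) | C=C(C)C(O)[C@H](COCOCc3ccccc3)[C@@]12C[C@@H](CC=C1)[C@@](C)(O)C2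
F11 | step 14 | ethyl (4E,6S)-7-[(benzyloxy)methoxy]-6-[(1R,5R,6S)-6-hydroxy-6-methylbicyclo[3.2.1]oct-2-en-1-yl]-4-methylhept-4-enoate | CCOC(=O)CC/C(C)=C/[C@H](COCOCc3ccccc3)[C@@]12C[C@@H](CC=C1)[C@@](C)(O)C2
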